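The target is disconnected at the interflavan bond C4(upper)–C8(lower) and, inside the lower catechin unit, at C2–C3 and C4–C4a of its pyran ring. That ring is a formal [4+2] adduct. C4a=C8a–O1=C2 (the phloroglucinol ring with its ortho carbon C4a, the ether oxygen O1 and the benzylic C2) is an aryl oxocarbenium ion. C3–C4 is O-benzylglycolaldehyde, used as a chiral prolinol-ether enamine. One flask forms both bonds, sets C2 and C3, and reduces off a temporary C4–N bond. The precursor is an acyclic benzotriazolyl aryl acetal. A Friedel–Crafts flavanyl transfer then joins the two units and hydrogenolysis ends the route.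

Key step: step 6

Remark: the acetal carbon of 7 and 9 is racemic; this is immaterial because it becomes a planar cation in step 6.

Step 1
Reactants: 1 7-hydroxy-4H-chromen-4-one
Product: 2 7-(benzyloxy)-4H-chromen-4-one
Conditions: BnBr, K2CO3, DMF, 50 °C
Reagents that add atoms: benzyl bromide, BrCc1ccccc1
Why: Williamson etherification of the phenol under carbonate conditions that leave the chromone ring closed; no stereocenter is formed.

Step 2
Reactants: 2 7-(benzyloxy)-4H-chromen-4-one; 3 3,4-bis(benzyloxy)phenylboronic acid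
Product: 4 (2S)-7-(benzyloxy)-2-[3,4-bis(benzyloxy)phenyl]chroman-4-one
Conditions: Pd(OCOCF3)2 (5 mol%), (R)-4-tert-butyl-2-(pyridin-2-yl)-4,5-dihydrooxazole (6 mol%), NH4PF6 (30 mol%), H2O, ClCH2CH2Cl, 60 °C
Reagents that add atoms: none
Why: Asymmetric conjugate addition of an arylboronic acid to a chromone with a cationic divalent palladium pyridine-oxazoline catalyst, in which the (R)-ligand should place the aryl group on the face of C2 that gives the 2S flavanone (enantiomeric purity to be raised by crystallisation) and the non-basic medium avoids retro-oxa-Michael racemisation.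

Step 3
Reactants: 4 (2S)-7-(benzyloxy)-2-[3,4-bis(benzyloxy)phenyl]chroman-4-one
Product: 5 (2S,4S)-7-(benzyloxy)-2-[3,4-bis(benzyloxy)phenyl]chroman-4-ol (2,4-cis)
Conditions: NaBH4, THF/MeOH, 0 °C
Reagents that add atoms: none
Why: Hydride reduction of the flavanone by axial attack on the half-chair with equatorial 2-aryl should give the 2,4-cis (4S) alcohol; the C4 configuration is lost again on ionisation in step 7, and C2 is not touched.

Step 4
Reactants: 6 3,4-bis(benzyloxy)benzaldehyde
Product: 7 1-{[3,4-bis(benzyloxy)phenyl](chloro)methyl}-1H-benzotriazole (racemic)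
Conditions: 1H-benzotriazole, SOCl2, toluene, 0 °C → rt
Reagents that add atoms: 1H-benzotriazole, c1ccc2[nH]nnc2c1; thionyl chloride, ClS(Cl)=O
Why: Condensation of the aldehyde with benzotriazole to the hemiaminal and its chlorination with SOCl2 is the standard entry to 1-(α-chloroalkyl)benzotriazoles; the benzyl ethers tolerate these conditions and the new center is racemic.

Step 5
Reactants: 8 3,5-bis(benzyloxy)phenol; 7 1-{[3,4-bis(benzyloxy)phenyl](chloro)methyl}-1H-benzotriazole
Product: 9 1-{[3,5-bis(benzyloxy)phenoxy][3,4-bis(benzyloxy)phenyl]methyl}-1H-benzotriazole (racemic)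
Conditions: NaH, DMF, 0 °C → rt
Reagents that add atoms: none
Why: Williamson-type O-alkylation of the sodium phenoxide by the reactive α-chloroalkyl benzotriazole; the polar aprotic solvent should favour attack through oxygen over ring carbon, and the basic medium keeps the acetal intact.

Step 6
Reactants: 9 1-{[3,5-bis(benzyloxy)phenoxy][3,4-bis(benzyloxy)phenyl]methyl}-1H-benzotriazole; 10 (benzyloxy)acetaldehyde; 11 (S)-2-{diphenyl[(trimethylsilyl)oxy]methyl}pyrrolidine
Product: 15 (2R,3S)-3,5,7-tris(benzyloxy)-2-[3,4-bis(benzyloxy)phenyl]chromane (3,5,7,3',4'-penta-O-benzyl-(+)-catechin), via enamine 12 (not isolated), via iminium ion 13 (not isolated), via 4-aminochroman 14 (not isolated)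
Conditions: 10 + 11, 4 Å MS, CH2Cl2, rt; then 9, ZnBr2 (30 mol%), −40 → 0 °C; then Et3SiH, CF3CO2H, −20 → 0 °C
Reagents that add atoms: none
Why: Proposed new method: ZnBr2 ionises the C–N bond of 9 to an E-configured aryl oxocarbenium ion (the cationic 2-oxadiene C4a=C8a–O1=C2), the α-carbon of the (E)-enamine 12 adds to it (C2–C3, ion 13), the iminium carbon so formed is attacked by the ortho carbon C4a of the phloroglucinol ring (C4–C4a, amine 14), and Et3SiH/CF3CO2H then exchanges the acid-labile benzylic C4–N bond for C4–H and returns the auxiliary 11. The closest known reaction types are the oxa-Povarov [4+2] reaction of aryl oxocarbenium ions with alkenes, the SN1-type α-alkylation of aldehydes through prolinol-ether enamines with stabilised cations, and the silane/acid cleavage of 2,4,6-trialkoxybenzyl amines; an enamine has not been used as the two-carbon partner of an oxa-Povarov reaction. The pyran ring closes in a 6-exo-trig Friedel–Crafts (Mannich-type) attack of the arene on the exocyclic C=N+ carbon. C3 is controlled by the auxiliary, whose CPh2OSiMe3 group shields one face of the s-trans (E)-enamine so that C2 bonds to the Re face of C3 (3S); C2 is controlled by the anti topicity expected for an E-oxocarbenium ion and an E-enamine in an open or endo transition state, as in anti-selective Mannich reactions of the same enamines, which gives the 2,3-trans (2R) relationship; the C4 center of 14 is transient. The step needs oxygen on C3 and not on C4, which the polarisation of the enamine secures, loss of benzotriazolide and not of aryloxide, which zinc coordination to the triazole secures, and cleavage of C4–N without opening of the C2–O1 benzylic ether, which the much higher stability of the 2,4,6-trioxygenated C4 cation at low acid strength and temperature secures.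

Step 7
Reactants: 5 (2S,4S)-7-(benzyloxy)-2-[3,4-bis(benzyloxy)phenyl]chroman-4-ol; 15 (2R,3S)-3,5,7-tris(benzyloxy)-2-[3,4-bis(benzyloxy)phenyl]chromane
Product: 16 (2R,3S)-3,5,7-tris(benzyloxy)-2-[3,4-bis(benzyloxy)phenyl]-8-{(2S,4R)-7-(benzyloxy)-2-[3,4-bis(benzyloxy)phenyl]chroman-4-yl}chromane (octa-O-benzyl ether of the target)
Conditions: 15 (3 equiv), Me3SiOTf (20 mol%), 4 Å MS, CH2Cl2, −40 → 0 °C
Reagents that add atoms: none
Why: Biomimetic Friedel–Crafts flavanyl transfer in which the acid ionises the 4-ol of 5 to a benzylic cation stabilised by the para 7-benzyloxy group and the excess of 15 captures it at C8, its most nucleophilic and less hindered free ring carbon, by axial attack on the half-chair with equatorial 2-aryl, so that the 2,4-trans (4R) isomer should predominate.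

Step 8
Reactants: 16 octa-O-benzyl ether of the target
Product: 17 (2R,3S)-2-(3,4-dihydroxyphenyl)-8-[(2S,4R)-2-(3,4-dihydroxyphenyl)-7-hydroxychroman-4-yl]chromane-3,5,7-triol (CNP0227165.4)
Conditions: H2 (1 atm), Pd(OH)2/C, THF/MeOH, rt
Reagents that add atoms: none
Why: Hydrogenolysis removes the seven aryl benzyl ethers and the 3-O-benzyl ether under neutral conditions that should leave the doubly benzylic C4–C8 bond, both pyran rings and all four stereocenters untouched.

Compound list
1 | 7-hydroxy-4H-chromen-4-one | O=c1ccoc2cc(O)ccc12 | starting material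
2 | 7-(benzyloxy)-4H-chromen-4-one | O=c1ccoc2cc(OCc3ccccc3)ccc12 | intermediate
3 | 3,4-bis(benzyloxy)phenylboronic acid | OB(O)c1ccc(OCc2ccccc2)c(OCc2ccccc2)c1 | starting material
4 | (2S)-7-(benzyloxy)-2-[3,4-bis(benzyloxy)phenyl]chroman-4-one | C(c1ccccc1)Oc1ccc2c(c1)O[C@H](c1ccc(OCc3ccccc3)c(OCc3ccccc3)c1)CC2=O | intermediate
5 | (2S,4S)-7-(benzyloxy)-2-[3,4-bis(benzyloxy)phenyl]chroman-4-ol | C(c1ccccc1)Oc1ccc2c(c1)O[C@H](c1ccc(OCc3ccccc3)c(OCc3ccccc3)c1)C[C@@H]2O | intermediate
6 | 3,4-bis(benzyloxy)benzaldehyde | O=Cc1ccc(OCc2ccccc2)c(OCc2ccccc2)c1 | starting material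
7 | 1-{[3,4-bis(benzyloxy)phenyl](chloro)methyl}-1H-benzotriazole (racemic) | ClC(c1ccc(OCc2ccccc2)c(OCc2ccccc2)c1)n1nnc2ccccc21 | intermediate
8 | 3,5-bis(benzyloxy)phenol | Oc1cc(OCc2ccccc2)cc(OCc2ccccc2)c1 | starting material
9 | 1-{[3,5-bis(benzyloxy)phenoxy][3,4-bis(benzyloxy)phenyl]methyl}-1H-benzotriazole (racemic) | c1ccccc1COc1cc(OCc2ccccc2)cc(OC(c2ccc(OCc3ccccc3)c(OCc3ccccc3)c2)n2nnc3ccccc32)c1 | intermediate
10 | (benzyloxy)acetaldehyde | O=CCOCc1ccccc1 | starting material
11 | (S)-2-{diphenyl[(trimethylsilyl)oxy]methyl}pyrrolidine | C[Si](C)(C)OC(c1ccccc1)(c1ccccc1)[C@@H]1CCCN1 | starting material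
12 | (S)-1-[(E)-2-(benzyloxy)ethenyl]-2-{diphenyl[(trimethylsilyl)oxy]methyl}pyrrolidine (enamine of 10 and 11) | C[Si](C)(C)OC(c1ccccc1)(c1ccccc1)[C@@H]1CCCN1/C=C/OCc1ccccc1 | intermediate
13 | iminium ion after C2–C3 bond formation: 3-[3,5-bis(benzyloxy)phenoxy]-2-(benzyloxy)-3-[3,4-bis(benzyloxy)phenyl]propylidene pyrrolidinium of 11, anti, 2R,3S in flavan numbering, benzotriazolide salt | c1c(OCc2ccccc2)cc(OCc2ccccc2)cc1O[C@H](c1ccc(OCc3ccccc3)c(OCc3ccccc3)c1)[C@@H](OCc1ccccc1)C=[N+]1CCC[C@H]1C(c1ccccc1)(c1ccccc1)O[Si](C)(C)C.c1ccc2[n-]nnc2c1 | intermediate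
14 | (2R,3S)-3,5,7-tris(benzyloxy)-2-[3,4-bis(benzyloxy)phenyl]-4-{(S)-2-[diphenyl(trimethylsilyloxy)methyl]pyrrolidin-1-yl}chromane (C4 configuration not defined) | c1c(OCc2ccccc2)cc(OCc2ccccc2)c2c1O[C@H](c1ccc(OCc3ccccc3)c(OCc3ccccc3)c1)[C@@H](OCc1ccccc1)C2N1CCC[C@H]1C(c1ccccc1)(c1ccccc1)O[Si](C)(C)C | intermediate
15 | (2R,3S)-3,5,7-tris(benzyloxy)-2-[3,4-bis(benzyloxy)phenyl]chromane | c1c(OCc2ccccc2)cc(OCc2ccccc2)c2c1O[C@H](c1ccc(OCc3ccccc3)c(OCc3ccccc3)c1)[C@@H](OCc1ccccc1)C2 | intermediate
16 | (2R,3S)-3,5,7-tris(benzyloxy)-2-[3,4-bis(benzyloxy)phenyl]-8-{(2S,4R)-7-(benzyloxy)-2-[3,4-bis(benzyloxy)phenyl]chroman-4-yl}chromane | C(c1ccccc1)Oc1ccc2c(c1)O[C@H](c1ccc(OCc3ccccc3)c(OCc3ccccc3)c1)C[C@H]2c1c(OCc3ccccc3)cc(OCc3ccccc3)c2c1O[C@H](c1ccc(OCc3ccccc3)c(OCc3ccccc3)c1)[C@@H](OCc1ccccc1)C2 | intermediate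
17 | (2R,3S)-2-(3,4-dihydroxyphenyl)-8-[(2S,4R)-2-(3,4-dihydroxyphenyl)-7-hydroxychroman-4-yl]chromane-3,5,7-triol | Oc1ccc2c(c1)O[C@H](c1ccc(O)c(O)c1)C[C@H]2c1c(O)cc(O)c2c1O[C@H](c1ccc(O)c(O)c1)[C@@H](O)C2 | target

Total step count: 8. Longest linear sequence: 5 steps (steps 1, 2, 3, 7, 8; equally steps 4, 5, 6, 7, 8).

Steps most likely to fail

Step 6 (Proposed new method). The acetal may ionise with loss of aryloxide instead of benzotriazolide. The anti selectivity at C2 in the C–C bond formation may be poor. The iminium ion may be reduced before the ring closes. The pyran may open at C2–O1 during the silane stage. Fallback with known chemistry: the de novo annulation is given up and the lower unit is taken from the chiral pool. The fallback sets out from alcohol 5. Commercial (+)-catechin is benzylated at its four phenols (BnBr, K2CO3, DMF) to 5,7,3',4'-tetra-O-benzyl-(+)-catechin F1. Alcohol 5 is coupled with an excess of F1 under the conditions of step 7 to the hepta-O-benzyl dimer with free 3-hydroxyl F2. Hydrogenolysis of F2 as in step 8 gives 17, where the route is rejoined.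

Step 7. The cation may be captured at C6 in competition with C8. The 2,4-cis epimer may form. The cation may eliminate to the flav-3-ene or condense with the ring of a second molecule of 5. Fallback: the order is inverted, so that the interflavan bond is made with a monocyclic arene and the lower pyran ring is built last. The fallback sets out from 5 and phenol 8. Friedel–Crafts alkylation ortho to the free hydroxyl (Me3SiOTf cat., CH2Cl2) should give (2S,4R)-7-(benzyloxy)-2-[3,4-bis(benzyloxy)phenyl]-4-[2,4-bis(benzyloxy)-6-hydroxyphenyl]chromane F3. O-Alkylation with 7 as in step 5 gives the benzotriazolyl acetal F4. The conditions of step 6 with enamine 12 then close the pyran ring through iminium ion F5 and 4-aminochroman F6, neither isolated, and deliver 16, where the route is rejoined. The only free carbon ortho to the acetal oxygen becomes C4a, so the 4→8 connectivity is fixed by construction.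

Step 2. Insertion into the electron-rich chromone may be slow, the boronic acid may protodeboronate, and the facial selectivity may be insufficient. Fallback: the fallback sets out from aldehyde 6. Claisen–Schmidt condensation with commercial 1-[4-(benzyloxy)-2-hydroxyphenyl]ethanone (KOH, EtOH) gives (E)-1-[4-(benzyloxy)-2-hydroxyphenyl]-3-[3,4-bis(benzyloxy)phenyl]prop-2-en-1-one F7. Oxa-Michael cyclisation (NaOAc, EtOH, reflux) gives racemic 7-(benzyloxy)-2-[3,4-bis(benzyloxy)phenyl]chroman-4-one F8. Asymmetric transfer hydrogenation with RuCl[(S,S)-TsDPEN](p-cymene) and HCO2H/Et3N, run as a kinetic resolution, should reduce the 2S ketone faster to the cis alcohol 5, where the route is rejoined. The slow-reacting 2R ketone is separated.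

Further compounds
F1 | step 6 | 5,7,3',4'-tetra-O-benzyl-(+)-catechin | c1c(OCc2ccccc2)cc(OCc2ccccc2)c2c1O[C@H](c1ccc(OCc3ccccc3)c(OCc3ccccc3)c1)[C@@H](O)C2
F2 | step 6 | (2R,3S)-5,7-bis(benzyloxy)-2-[3,4-bis(benzyloxy)phenyl]-8-{(2S,4R)-7-(benzyloxy)-2-[3,4-bis(benzyloxy)phenyl]chroman-4-yl}chroman-3-ol | C(c1ccccc1)Oc1ccc2c(c1)O[C@H](c1ccc(OCc3ccccc3)c(OCc3ccccc3)c1)C[C@H]2c1c(OCc3ccccc3)cc(OCc3ccccc3)c2c1O[C@H](c1ccc(OCc3ccccc3)c(OCc3ccccc3)c1)[C@@H](O)C2
F3 | step 7 | (2S,4R)-7-(benzyloxy)-2-[3,4-bis(benzyloxy)phenyl]-4-[2,4-bis(benzyloxy)-6-hydroxyphenyl]chromane | C(c1ccccc1)Oc1ccc2c(c1)O[C@H](c1ccc(OCc3ccccc3)c(OCc3ccccc3)c1)C[C@H]2c1c(OCc3ccccc3)cc(OCc3ccccc3)cc1O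
F4 | step 7 | benzotriazolyl acetal of F3 with the 3,4-bis(benzyloxy)benzylidene unit (acetal carbon racemic) | C(c1ccccc1)Oc1ccc2c(c1)O[C@H](c1ccc(OCc3ccccc3)c(OCc3ccccc3)c1)C[C@H]2c1c(OCc3ccccc3)cc(OCc3ccccc3)cc1OC(c1ccc(OCc3ccccc3)c(OCc3ccccc3)c1)n1nnc3ccccc31
F5 | step 7 | iminium ion from F4 and enamine 12 after C2–C3 bond formation, benzotriazolide salt | C(c1ccccc1)Oc1ccc2c(c1)O[C@H](c1ccc(OCc3ccccc3)c(OCc3ccccc3)c1)C[C@H]2c1c(OCc3ccccc3)cc(OCc3ccccc3)cc1O[C@H](c1ccc(OCc3ccccc3)c(OCc3ccccc3)c1)[C@@H](OCc1ccccc1)C=[N+]1CCC[C@H]1C(c1ccccc1)(c1ccccc1)O[Si](C)(C)C.c1ccc2[n-]nnc2c1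
F6 | step 7 | 4-(pyrrolidin-1-yl) derivative of 16 carrying the auxiliary at C4 of the lower unit | C(c1ccccc1)Oc1ccc2c(c1)O[C@H](c1ccc(OCc3ccccc3)c(OCc3ccccc3)c1)C[C@H]2c1c(OCc3ccccc3)cc(OCc3ccccc3)c2c1O[C@H](c1ccc(OCc3ccccc3)c(OCc3ccccc3)c1)[C@@H](OCc1ccccc1)C2N1CCC[C@H]1C(c1ccccc1)(c1ccccc1)O[Si](C)(C)C
F7 | step 2 | (E)-1-[4-(benzyloxy)-2-hydroxyphenyl]-3-[3,4-bis(benzyloxy)phenyl]prop-2-en-1-one | O=C(/C=C/c1ccc(OCc2ccccc2)c(OCc2ccccc2)c1)c1ccc(OCc2ccccc2)cc1O
F8 | step 2 | racemic 7-(benzyloxy)-2-[3,4-bis(benzyloxy)phenyl]chroman-4-one | O=C1CC(c2ccc(OCc3ccccc3)c(OCc3ccccc3)c2)Oc2cc(OCc3ccccc3)ccc12
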